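**Retrosynthetic overview**
- Ring A is a hydroquinone in which C1' bears the chain, C3' and C6' the oxygens and C5' the methyl. The C6' oxygen lies between the two carbon-substituted ring atoms and the C3' oxygen between two CH (C2', C4'). A propenyl(methoxy)carbene of chromium (C3', C4', C5' and the ring methyl), a terminal alkyne (C1', C2') and one CO (C6') assemble exactly this pattern.
- Key disconnection: bonds C2'–C3', C1'–C6' and C5'–C6', giving carbene complex 21 and the complete side-chain enyne 16. Ring A is the only ring formed and it is formed last; the furan ring is bought as 3-methylfuran.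
- Enyne 16: the alkyne comes from Cu-catalysed alkynylation of an allylic bromide, C2=C3 from Zr-catalysed methylalumination with formaldehyde trapping, C4–C5 (5S) from catalyst-controlled propargylation of dienal 9, and the C12–furan bond from alkylation of lithiated 3-methylfuran with a geraniol-derived bromide.
- End game: desilylation, oxidation of the 4-methoxyphenol to the quinone, and dithionite reduction, so that the air-sensitive hydroquinone appears in the last operation.

Key step: step 14

Remark: chain carbons are numbered C1 (CH2 on ring A) to C12 (CH2 on the furan), and the carbons of ring A are numbered C1' (chain), C2' (H), C3' (O), C4' (H), C5' (CH3), C6' (O). The target is the (2E,5S,6E,10E) isomer. The geraniol oxygen is carried as a silyl ether because an ester would not survive the furyllithium of step 4.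

**Route**

Step 1
Reactants: 1 geraniol, (2E)-3,7-dimethylocta-2,6-dien-1-ol
Product: 2 tert-butyl{[(2E)-3,7-dimethylocta-2,6-dien-1-yl]oxy}dimethylsilane
Conditions: t-BuMe2SiCl, imidazole, DMF, 0 °C → rt
Reagents that add atoms: tert-butyldimethylsilyl chloride, CC(C)(C)[Si](C)(C)Cl
Why: Standard silylation of a primary allylic alcohol, giving an ether that is inert to the organolithium of step 4.

Step 2
Reactants: 2 geranyl silyl ether
Product: 3 (2E,6E)-8-[(tert-butyldimethylsilyl)oxy]-2,6-dimethylocta-2,6-dien-1-ol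
Conditions: SeO2 (0.3 equiv), t-BuOOH, salicylic acid (cat.), CH2Cl2, rt
Reagents that add atoms: selenium dioxide, O=[Se]=O (delivers the oxygen); tert-butyl hydroperoxide, CC(C)(C)OO (restores it)
Why: Riley allylic oxidation (ene reaction, then [2,3]-sigmatropic shift) should hydroxylate the (E)-methyl group of the electron-rich terminal alkene, the 2,3-alkene being deactivated by its allylic oxygen.

Step 3
Reactants: 3 allylic alcohol
Product: 4 {[(2E,6E)-8-bromo-3,7-dimethylocta-2,6-dien-1-yl]oxy}(tert-butyl)dimethylsilane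
Conditions: CBr4, PPh3, CH2Cl2, 0 °C
Reagents that add atoms: carbon tetrabromide, BrC(Br)(Br)Br
Why: Appel bromination of a primary allylic alcohol under neutral conditions should proceed without allylic transposition and leave the silyl ether intact.

Step 4
Reactants: 5 3-methylfuran; 4 allylic bromide
Product: 7 tert-butyl{[(2E,6E)-3,7-dimethyl-8-(4-methylfuran-2-yl)octa-2,6-dien-1-yl]oxy}dimethylsilane, via (4-methylfuran-2-yl)lithium 6 (not isolated)
Conditions: n-BuLi, THF, −78 → 0 °C; then 4, −78 °C → rt
Reagents that add atoms: none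
Why: Alpha-lithiation of the furan is expected mainly at the alpha position remote from the methyl group, and the furyllithium should displace the primary allylic bromide by SN2 (classical furan alkylation) to give the 2,4-disubstituted furan; any 2,3-isomer is to be removed here.

Step 5
Reactants: 7 furyl silyl ether
Product: 8 (2E,6E)-3,7-dimethyl-8-(4-methylfuran-2-yl)octa-2,6-dien-1-ol
Conditions: Bu4NF, THF, 0 °C → rt
Reagents that add atoms: none
Why: Fluoride cleavage of a primary silyl ether.

Step 6
Reactants: 8 dienol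
Product: 9 (2E,6E)-3,7-dimethyl-8-(4-methylfuran-2-yl)octa-2,6-dienal
Conditions: MnO2, CH2Cl2, rt
Reagents that add atoms: none
Why: MnO2 oxidises allylic alcohols selectively to enals and should neither touch the furan nor isomerise the 2E alkene.

Step 7
Reactants: 9 dienal
Product: 10 (4S,5E,9E)-6,10-dimethyl-11-(4-methylfuran-2-yl)undeca-5,9-dien-1-yn-4-ol
Conditions: allenylboronic acid pinacol ester, (S)-3,3'-bis(2,4,6-triisopropylphenyl)-1,1'-binaphthyl-2,2'-diyl hydrogen phosphate (10 mol%), 4 Å molecular sieves, toluene, 0 °C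
Reagents that add atoms: allenylboronic acid pinacol ester, C=C=CB1OC(C)(C)C(C)(C)O1
Why: Chiral phosphoric acid-catalysed allenylboration (asymmetric propargylation) through a closed six-membered SE2' transition state; the (S)-acid is expected, on the model established for aryl and alkenyl aldehydes, to deliver the propargyl group to the Si face and so set C5 as S.

Step 8
Reactants: 10 homopropargylic alcohol
Product: 11 tert-butyl{[(4S,5E,9E)-6,10-dimethyl-11-(4-methylfuran-2-yl)undeca-5,9-dien-1-yn-4-yl]oxy}dimethylsilane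
Conditions: t-BuMe2SiCl, imidazole, DMF, rt
Reagents that add atoms: tert-butyldimethylsilyl chloride, CC(C)(C)[Si](C)(C)Cl
Why: Silylation protects the secondary allylic alcohol before the organoaluminium and organomagnesium steps and does not touch the stereocentre.

Step 9
Reactants: 11 silylated enyne
Product: 13 (2E,5S,6E,10E)-5-[(tert-butyldimethylsilyl)oxy]-3,7,11-trimethyl-12-(4-methylfuran-2-yl)dodeca-2,6,10-trien-1-ol, via alkenyldimethylalane 12 (not isolated)
Conditions: AlMe3, Cp2ZrCl2 (0.25 equiv), CH2Cl2, 0 °C → rt; then (CH2O)n, 0 °C → rt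
Reagents that add atoms: trimethylaluminium, C[Al](C)C; formaldehyde (as paraformaldehyde), C=O
Why: Negishi Zr-catalysed methylalumination adds CH3 and Al syn across the terminal alkyne with CH3 on the internal carbon, and formaldehyde traps the alkenylalane with retention to give the (2E)-trisubstituted allylic alcohol; the trisubstituted alkenes are inert.

Step 10
Reactants: 13 allylic alcohol
Product: 14 {[(2E,5S,6E,10E)-1-bromo-3,7,11-trimethyl-12-(4-methylfuran-2-yl)dodeca-2,6,10-trien-5-yl]oxy}(tert-butyl)dimethylsilane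
Conditions: CBr4, PPh3, CH2Cl2, −20 → 0 °C
Reagents that add atoms: carbon tetrabromide, BrC(Br)(Br)Br
Why: Appel bromination of the primary allylic alcohol; the secondary silyl ether and the alkene geometry should be unaffected.

Step 11
Reactants: 14 allylic bromide
Product: 15 tert-butyldimethyl{[(4E,7S,8E,12E)-5,9,13-trimethyl-14-(4-methylfuran-2-yl)-1-(trimethylsilyl)tetradeca-4,8,12-trien-1-yn-7-yl]oxy}silane
Conditions: Me3SiC≡CMgBr, CuBr·SMe2 (10 mol%), THF, 0 → 50 °C
Reagents that add atoms: [(trimethylsilyl)ethynyl]magnesium bromide, C[Si](C)(C)C#C[Mg]Br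
Why: Copper-catalysed coupling of an alkynyl Grignard reagent with a primary allylic bromide should give the skipped enyne by SN2 attack at the unhindered CH2 (SN2' would require attack at the fully substituted C3), and the silyl cap prevents a second allylation.

Step 12
Reactants: 15 silylalkyne
Product: 16 tert-butyldimethyl{[(4E,7S,8E,12E)-5,9,13-trimethyl-14-(4-methylfuran-2-yl)tetradeca-4,8,12-trien-1-yn-7-yl]oxy}silane
Conditions: K2CO3, MeOH/THF, rt
Reagents that add atoms: none
Why: Carbonate-mediated methanolysis of the alkynyl C–Si bond should free the terminal alkyne without cleaving the O-silyl ether or isomerising the skipped enyne.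

Step 13
Reactants: 17 (E)-1-bromoprop-1-ene; 18 chromium hexacarbonyl, Cr(CO)6
Product: 21 pentacarbonyl[(2E)-1-methoxybut-2-en-1-ylidene]chromium, via (E)-prop-1-enyllithium 19 (not isolated), via lithium chromium acylate 20 (not isolated)
Conditions: t-BuLi (2 equiv), Et2O, −78 °C; Cr(CO)6, −78 °C → rt; Me3OBF4, CH2Cl2/H2O, 0 °C
Reagents that add atoms: trimethyloxonium tetrafluoroborate, C[O+](C)C.F[B-](F)(F)F
Why: Fischer carbene synthesis: bromine–lithium exchange with retention of alkene geometry, addition of the alkenyllithium to a CO ligand of Cr(CO)6, and O-methylation of the acylate.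

Step 14
Reactants: 16 terminal enyne; 21 carbene complex
Product: 23 2-[(2E,5S,6E,10E)-5-[(tert-butyldimethylsilyl)oxy]-3,7,11-trimethyl-12-(4-methylfuran-2-yl)dodeca-2,6,10-trien-1-yl]-4-methoxy-6-methylphenol, via tricarbonylchromium arene complex 22 (not isolated)
Conditions: 21 (1.2 equiv), THF (0.05 M), 50 °C, Ar; then air, EtOAc, rt
Reagents that add atoms: none
Why: Thermal loss of one cis CO from the 18-electron zerovalent chromium carbene 21 opens a site at which the terminal alkyne of 16 binds and inserts into the Cr=C bond, its CH carbon joining the carbene carbon (bond C2'–C3') to give a chromium vinylcarbene, and migratory CO insertion then forms the chromium-bound dienylketene (bond C1'–C6'). Ring A closes by 6-pi electrocyclisation of this ketene onto the methyl-bearing propenyl carbon (bond C5'–C6'), and enolisation of the cyclohexadienone gives the 4-methoxyphenol as its Cr(CO)3 complex 22, from which air should release 23. The closest known reaction type is the Dötz benzannulation of alkenyl(methoxy)carbene chromium complexes with terminal alkynes, allyl-substituted alkynes (1,4-enynes) included. No stereocentre is formed, and C5, remote from the alkyne and masked as its silyl ether, is not touched. The step needs regioselective alkyne insertion, which the steric difference between H and the chain CH2 should secure by placing the larger substituent beside the CO-derived carbon C6', so that the chain ends ortho to the free OH and the alkyne CH beside the methoxy carbon C3'. It also needs the chain alkenes and the furan to stay out: the alkenes are trisubstituted, the nearest is held one CH2 from the alkyne and so cannot be reached by the vinylcarbene, and keeping the alkyne limiting in dilute THF should suppress uptake of a second alkyne.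

Step 15
Reactants: 23 silylated 4-methoxyphenol
Product: 24 2-[(2E,5S,6E,10E)-5-hydroxy-3,7,11-trimethyl-12-(4-methylfuran-2-yl)dodeca-2,6,10-trien-1-yl]-4-methoxy-6-methylphenol
Conditions: Bu4NF, AcOH (1:1), THF, rt, Ar
Reagents that add atoms: none
Why: Buffered fluoride cleaves the secondary silyl ether while acetic acid keeps the electron-rich phenol protonated and so less prone to air oxidation; desilylating here keeps fluoride away from the later quinone.

Step 16
Reactants: 24 4-methoxyphenol
Product: 25 2-[(2E,5S,6E,10E)-5-hydroxy-3,7,11-trimethyl-12-(4-methylfuran-2-yl)dodeca-2,6,10-trien-1-yl]-6-methylcyclohexa-2,5-diene-1,4-dione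
Conditions: PhI(OAc)2, MeCN/H2O (2:1), 0 °C
Reagents that add atoms: water, O
Why: Oxidation of a 4-methoxyphenol by a trivalent iodine reagent: ligand exchange at iodine, attack of water at the para carbon C3' and loss of methanol from the hemiketal give the 1,4-benzoquinone, the phenol reacting much faster than the alkenes, the alcohol or the furan.

Step 17
Reactants: 25 quinone
Product: 26 2-[(2E,5S,6E,10E)-5-hydroxy-3,7,11-trimethyl-12-(4-methylfuran-2-yl)dodeca-2,6,10-trien-1-yl]-6-methylbenzene-1,4-diol (the target)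
Conditions: Na2S2O4, EtOAc/H2O, rt, Ar
Reagents that add atoms: none
Why: Two-electron reduction of the quinone by dithionite in a two-phase system gives the hydroquinone under neutral conditions, so the air-sensitive target is formed last and is isolated by extraction under argon.

**Compound list**

1 | geraniol, (2E)-3,7-dimethylocta-2,6-dien-1-ol | CC(C)=CCC/C(C)=C/CO | starting material
2 | tert-butyl{[(2E)-3,7-dimethylocta-2,6-dien-1-yl]oxy}dimethylsilane | CC(C)=CCC/C(C)=C/CO[Si](C)(C)C(C)(C)C | intermediate
3 | (2E,6E)-8-[(tert-butyldimethylsilyl)oxy]-2,6-dimethylocta-2,6-dien-1-ol | OC/C(C)=C/CC/C(C)=C/CO[Si](C)(C)C(C)(C)C | intermediate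
4 | {[(2E,6E)-8-bromo-3,7-dimethylocta-2,6-dien-1-yl]oxy}(tert-butyl)dimethylsilane | BrC/C(C)=C/CC/C(C)=C/CO[Si](C)(C)C(C)(C)C | intermediate
5 | 3-methylfuran | Cc1ccoc1 | starting material
6 | (4-methylfuran-2-yl)lithium | [Li]c1cc(C)co1 | intermediate (not isolated)
7 | tert-butyl{[(2E,6E)-3,7-dimethyl-8-(4-methylfuran-2-yl)octa-2,6-dien-1-yl]oxy}dimethylsilane | Cc1cc(C/C(C)=C/CC/C(C)=C/CO[Si](C)(C)C(C)(C)C)oc1 | intermediate
8 | (2E,6E)-3,7-dimethyl-8-(4-methylfuran-2-yl)octa-2,6-dien-1-ol | Cc1cc(C/C(C)=C/CC/C(C)=C/CO)oc1 | intermediate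
9 | (2E,6E)-3,7-dimethyl-8-(4-methylfuran-2-yl)octa-2,6-dienal | Cc1cc(C/C(C)=C/CC/C(C)=C/C=O)oc1 | intermediate
10 | (4S,5E,9E)-6,10-dimethyl-11-(4-methylfuran-2-yl)undeca-5,9-dien-1-yn-4-ol | C/C(=C\[C@@H](O)CC#C)CC/C=C(\C)Cc1cc(C)co1 | intermediate
11 | tert-butyl{[(4S,5E,9E)-6,10-dimethyl-11-(4-methylfuran-2-yl)undeca-5,9-dien-1-yn-4-yl]oxy}dimethylsilane | C/C(=C\[C@@H](O[Si](C)(C)C(C)(C)C)CC#C)CC/C=C(\C)Cc1cc(C)co1 | intermediate
12 | [(1E,4S,5E,9E)-4-[(tert-butyldimethylsilyl)oxy]-2,6,10-trimethyl-11-(4-methylfuran-2-yl)undeca-1,5,9-trien-1-yl]dimethylalane | C/C(=C\[C@@H](O[Si](C)(C)C(C)(C)C)C/C(C)=C/[Al](C)C)CC/C=C(\C)Cc1cc(C)co1 | intermediate (not isolated)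
13 | (2E,5S,6E,10E)-5-[(tert-butyldimethylsilyl)oxy]-3,7,11-trimethyl-12-(4-methylfuran-2-yl)dodeca-2,6,10-trien-1-ol | C/C(=C\[C@@H](O[Si](C)(C)C(C)(C)C)C/C(C)=C/CO)CC/C=C(\C)Cc1cc(C)co1 | intermediate
14 | {[(2E,5S,6E,10E)-1-bromo-3,7,11-trimethyl-12-(4-methylfuran-2-yl)dodeca-2,6,10-trien-5-yl]oxy}(tert-butyl)dimethylsilane | C/C(=C\[C@@H](O[Si](C)(C)C(C)(C)C)C/C(C)=C/CBr)CC/C=C(\C)Cc1cc(C)co1 | intermediate
15 | tert-butyldimethyl{[(4E,7S,8E,12E)-5,9,13-trimethyl-14-(4-methylfuran-2-yl)-1-(trimethylsilyl)tetradeca-4,8,12-trien-1-yn-7-yl]oxy}silane | C/C(=C\[C@@H](O[Si](C)(C)C(C)(C)C)C/C(C)=C/CC#C[Si](C)(C)C)CC/C=C(\C)Cc1cc(C)co1 | intermediate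
16 | tert-butyldimethyl{[(4E,7S,8E,12E)-5,9,13-trimethyl-14-(4-methylfuran-2-yl)tetradeca-4,8,12-trien-1-yn-7-yl]oxy}silane | C/C(=C\[C@@H](O[Si](C)(C)C(C)(C)C)C/C(C)=C/CC#C)CC/C=C(\C)Cc1cc(C)co1 | intermediate (key-step precursor)
17 | (E)-1-bromoprop-1-ene | C/C=C/Br | starting material
18 | chromium hexacarbonyl, Cr(CO)6 | O=C=[Cr](=C=O)(=C=O)(=C=O)(=C=O)=C=O | starting material
19 | (E)-prop-1-enyllithium | C/C=C/[Li] | intermediate (not isolated)
20 | lithium pentacarbonyl[(2E)-1-oxidobut-2-en-1-ylidene]chromate (lithium acylate) | C/C=C/C(O[Li])=[Cr](=C=O)(=C=O)(=C=O)(=C=O)=C=O | intermediate (not isolated)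
21 | pentacarbonyl[(2E)-1-methoxybut-2-en-1-ylidene]chromium | C/C=C/C(OC)=[Cr](=C=O)(=C=O)(=C=O)(=C=O)=C=O | intermediate (key-step precursor)
22 | tricarbonyl(hexahapto-arene)chromium complex of 23 (SMILES shows the arene and the Cr(CO)3 fragment bound to ring A as two parts) | C/C(=C\[C@@H](O[Si](C)(C)C(C)(C)C)C/C(C)=C/Cc1cc(OC)cc(C)c1O)CC/C=C(\C)Cc1cc(C)co1.O=C=[Cr](=C=O)=C=O | intermediate (not isolated)
23 | 2-[(2E,5S,6E,10E)-5-[(tert-butyldimethylsilyl)oxy]-3,7,11-trimethyl-12-(4-methylfuran-2-yl)dodeca-2,6,10-trien-1-yl]-4-methoxy-6-methylphenol | C/C(=C\[C@@H](O[Si](C)(C)C(C)(C)C)C/C(C)=C/Cc1cc(OC)cc(C)c1O)CC/C=C(\C)Cc1cc(C)co1 | intermediate (key-step product)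
24 | 2-[(2E,5S,6E,10E)-5-hydroxy-3,7,11-trimethyl-12-(4-methylfuran-2-yl)dodeca-2,6,10-trien-1-yl]-4-methoxy-6-methylphenol | C/C(=C\[C@@H](O)C/C(C)=C/Cc1cc(OC)cc(C)c1O)CC/C=C(\C)Cc1cc(C)co1 | intermediate
25 | 2-[(2E,5S,6E,10E)-5-hydroxy-3,7,11-trimethyl-12-(4-methylfuran-2-yl)dodeca-2,6,10-trien-1-yl]-6-methylcyclohexa-2,5-diene-1,4-dione | C/C(=C\[C@@H](O)C/C(C)=C/CC1=CC(=O)C=C(C)C1=O)CC/C=C(\C)Cc1cc(C)co1 | intermediate
26 | 2-[(2E,5S,6E,10E)-5-hydroxy-3,7,11-trimethyl-12-(4-methylfuran-2-yl)dodeca-2,6,10-trien-1-yl]-6-methylbenzene-1,4-diol (CNP0172089.1) | C/C(=C\[C@@H](O)C/C(C)=C/Cc1cc(O)cc(C)c1O)CC/C=C(\C)Cc1cc(C)co1 | target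

**Step count and risks**

Total step count: 17. Longest linear sequence: 16 (steps 1–12, then 14–17; step 13 is the side branch).

Steps most likely to fail:

1. Step 14 (benzannulation). The alkyne may insert with imperfect regiocontrol, take up a second alkyne or fail to insert CO, and the electron-rich phenol may be oxidised while chromium is removed. Fallback: the ring is bought and the C1'–C1 bond is made instead. It sets out from allylic bromide 14. Commercial 4-methoxy-2-methylphenol is brominated at its only free position ortho to OH (N-bromosuccinimide, CH2Cl2, 0 °C) to give 2-bromo-4-methoxy-6-methylphenol F1. Treatment with n-BuLi (1 equiv) and then t-BuLi (2 equiv) in Et2O at −78 °C should give lithium 2-lithio-4-methoxy-6-methylphenoxide F2. Its aryl carbon displaces the bromide of 14 (CuBr·SMe2 catalysis if needed) to give the lithium phenoxide of 23 F3, and aqueous NH4Cl protonates it to bring the route back at 23.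

2. Step 4 (furan alkylation). Deprotonation may compete at the alpha position beside the methyl group and carry a regioisomeric furan through the route. Fallback: a bromine atom blocks that position. It sets out from bromide 4 and 3-methylfuran 5. Electrophilic bromination of 5 at the alpha position next to the methyl group (N-bromosuccinimide, DMF, 0 °C) gives 2-bromo-3-methylfuran F4. LiN(iPr)2 (THF, −78 °C) removes its only alpha proton to give (5-bromo-4-methylfuran-2-yl)lithium F5, which is alkylated by 4 to give {[(2E,6E)-8-(5-bromo-4-methylfuran-2-yl)-3,7-dimethylocta-2,6-dien-1-yl]oxy}(tert-butyl)dimethylsilane F6. Bromine–lithium exchange (t-BuLi, THF, −78 °C) gives {5-[(2E,6E)-8-[(tert-butyldimethylsilyl)oxy]-2,6-dimethylocta-2,6-dien-1-yl]-3-methylfuran-2-yl}lithium F7, and methanol protonates it to return at 7.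

3. Step 7 (asymmetric propargylation). Facial discrimination by the catalyst may be weak on an enal that carries two beta substituents, and addition may be slow. Fallback: racemic addition followed by enzymatic kinetic resolution. It sets out from dienal 9. Zinc-mediated Barbier propargylation (propargyl bromide, Zn, THF/aqueous NH4Cl) gives racemic (5E,9E)-6,10-dimethyl-11-(4-methylfuran-2-yl)undeca-5,9-dien-1-yn-4-ol F8. Acylation with vinyl acetate and immobilised Candida antarctica lipase B is expected, by the empirical rule for secondary alcohols, to convert the R enantiomer into (4R,5E,9E)-6,10-dimethyl-11-(4-methylfuran-2-yl)undeca-5,9-dien-1-yn-4-yl acetate F9 and to leave the S alcohol, which is separated and returns at 10.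

**Further compounds**

F1 | step 14 | 2-bromo-4-methoxy-6-methylphenol | COc1cc(C)c(O)c(Br)c1
F2 | step 14 | lithium 2-lithio-4-methoxy-6-methylphenoxide | COc1cc(C)c(O[Li])c([Li])c1
F3 | step 14 | lithium 2-[(2E,5S,6E,10E)-5-[(tert-butyldimethylsilyl)oxy]-3,7,11-trimethyl-12-(4-methylfuran-2-yl)dodeca-2,6,10-trien-1-yl]-4-methoxy-6-methylphenoxide | C/C(=C\[C@@H](O[Si](C)(C)C(C)(C)C)C/C(C)=C/Cc1cc(OC)cc(C)c1O[Li])CC/C=C(\C)Cc1cc(C)co1
F4 | step 4 | 2-bromo-3-methylfuran | Cc1ccoc1Br
F5 | step 4 | (5-bromo-4-methylfuran-2-yl)lithium | [Li]c1cc(C)c(Br)o1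
F6 | step 4 | {[(2E,6E)-8-(5-bromo-4-methylfuran-2-yl)-3,7-dimethylocta-2,6-dien-1-yl]oxy}(tert-butyl)dimethylsilane | Cc1cc(C/C(C)=C/CC/C(C)=C/CO[Si](C)(C)C(C)(C)C)oc1Br
F7 | step 4 | {5-[(2E,6E)-8-[(tert-butyldimethylsilyl)oxy]-2,6-dimethylocta-2,6-dien-1-yl]-3-methylfuran-2-yl}lithium | Cc1cc(C/C(C)=C/CC/C(C)=C/CO[Si](C)(C)C(C)(C)C)oc1[Li]
F8 | step 7 | racemic (5E,9E)-6,10-dimethyl-11-(4-methylfuran-2-yl)undeca-5,9-dien-1-yn-4-ol | C/C(=C\C(O)CC#C)CC/C=C(\C)Cc1cc(C)co1
F9 | step 7 | (4R,5E,9E)-6,10-dimethyl-11-(4-methylfuran-2-yl)undeca-5,9-dien-1-yn-4-yl acetate | C/C(=C\[C@H](OC(C)=O)CC#C)CC/C=C(\C)Cc1cc(C)co1
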